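The tricycle is cut at the cyclobutane C4–C5–C10–C9. Because C10 is a one-carbon bridge between C5 and C9 of the six-membered ring C4–C5–C6–C7–C8–C9, the four-membered ring is the [2+2] adduct of a C9=C10 ketene with the trisubstituted C4=C5 alkene of an acyclic, oxygenated farnesane-type dienoic acid. One thermal operation turns a (2E,6E)-dienoyl chloride into the bicyclo[3.1.1]heptenone, forming C10–C5 and C9–C4, both rings and the stereocentres C4, C5 and C9. The precursor carries the (3R)-silyloxy group that must steer the alkene face, the C1 ketone, and a C11 benzoate that later releases the C11 enolate for closure of the seven-membered ring.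

Key step: step 8

Atom labels used throughout: C1 bears the methacrylate, C3 the isobutyrate, C4 is the methyl-bearing quaternary carbon, C6 the ring ketone, C8 the methyl-bearing alkene carbon, C11 the gem-dimethyl carbon; the chain C3–C2–C1–C11 spans C4 and C10 (seven-membered ring).
Assumption: (−)-Ipc2BCl [Ipc = isopinocampheyl, from (+)-α-pinene] is taken to add the methyl ketone enolate to the Re face of the enal and so to give the (3R)-carbinol; configuration and enantiomeric purity of 7 are to be checked before material is committed.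
Remark: HCl is expected to be lost from the (2E)-enoyl chloride mainly across C10 and the C8 methyl, so the cycloadduct should first appear mainly as the exocyclic alkene; step 8 therefore includes migration of that double bond into the ring.

Step 1
Reactants: 1 3-hydroxy-3-methylbutan-2-one
Product: 2 2-methyl-3-oxobutan-2-yl benzoate
Conditions: PhCOCl, pyridine, 4-(dimethylamino)pyridine (cat.), CH2Cl2, 40 °C
Reagents that add atoms: benzoyl chloride O=C(Cl)c1ccccc1
Why: Nucleophile-catalysed esterification of the tertiary α-ketol through the N-acylpyridinium salt; the benzoate marks the future C11 for reductive enolate formation, so that no regioselective α-halogenation is needed after the key step.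

Step 2
Reactants: 3 geranyl acetate
Product: 5 (2E,6E)-3,7-dimethyl-8-oxoocta-2,6-dien-1-yl acetate, via allylic alcohol 4 (not isolated)
Conditions: SeO2 (cat.), t-BuOOH, 2-hydroxybenzoic acid (cat.), CH2Cl2, rt; aqueous work-up; then MnO2, CH2Cl2, rt
Reagents that add atoms: selenium dioxide O=[Se]=O (catalytic oxygen carrier); tert-butyl hydroperoxide CC(C)(C)OO
Why: Riley oxidation (ene reaction, then [2,3]-sigmatropic shift) attacks the (E)-methyl group of the more electron-rich terminal alkene, and MnO2 takes the crude allylic alcohol to the (E)-enal without touching the acetate.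

Step 3
Reactants: 2 2-methyl-3-oxobutan-2-yl benzoate; 5 (2E,6E)-3,7-dimethyl-8-oxoocta-2,6-dien-1-yl acetate
Product: 7 (2E,6E,8R)-1-acetoxy-8-hydroxy-3,7,11-trimethyl-10-oxododeca-2,6-dien-11-yl benzoate (dodecadiene C8 = C3 of the target), via enol diisopinocampheylborinate 6 (not isolated)
Conditions: (−)-Ipc2BCl, Et3N, Et2O, 0 °C; then 5, −78 → −20 °C; H2O2, MeOH, pH 7 buffer
Reagents that add atoms: none
Why: Boron-mediated aldol reaction of a methyl ketone that can enolise only at its methyl group, in which the isopinocampheyl ligands should direct the enolate to the Re face of the enal and so set C3 as R.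

Step 4
Reactants: 7 aldol adduct
Product: 8 (2E,6E,8R)-1-acetoxy-3,7,11-trimethyl-10-oxo-8-[(triisopropylsilyl)oxy]dodeca-2,6-dien-11-yl benzoate
Conditions: iPr3SiOTf, 2,6-dimethylpyridine, CH2Cl2, −78 → 0 °C
Reagents that add atoms: triisopropylsilyl trifluoromethanesulfonate CC(C)[Si](C(C)C)(C(C)C)OS(=O)(=O)C(F)(F)F
Why: O-silylation of the secondary allylic alcohol with a silyl triflate and a hindered pyridine base; the bulky triisopropylsilyl group is chosen because it is ill-suited to the in-plane position next to C5 during step 8 and survives the mildly acidic alkene migration.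

Step 5
Reactants: 8 silyl ether acetate
Product: 9 (2E,6E,8R)-1-hydroxy-3,7,11-trimethyl-10-oxo-8-[(triisopropylsilyl)oxy]dodeca-2,6-dien-11-yl benzoate
Conditions: K2CO3 (cat.), MeOH, 0 °C, short reaction time
Reagents that add atoms: none
Why: Base-catalysed transesterification removes the primary allylic acetate much faster than the hindered tertiary benzoate, and the low temperature spares the β-silyloxy ketone.

Step 6
Reactants: 9 allylic alcohol
Product: 11 (2E,6E,8R)-11-(benzoyloxy)-3,7,11-trimethyl-10-oxo-8-[(triisopropylsilyl)oxy]dodeca-2,6-dienoic acid, via enal 10 (not isolated)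
Conditions: MnO2, CH2Cl2, rt; filter; then NaClO2, NaH2PO4, 2-methyl-2-butene, t-BuOH/H2O, 0 °C → rt
Reagents that add atoms: sodium chlorite [Na+].[O-]Cl=O
Why: Allylic oxidation with MnO2 followed by Pinnick oxidation of the crude enal gives the (2E)-enoic acid, chlorite leaving ketone, silyl ether, benzoate and the isolated alkene untouched while the alkene scavenger removes hypochlorite.

Step 7
Reactants: 11 dienoic acid
Product: 12 (2E,6E,8R)-11-(benzoyloxy)-3,7,11-trimethyl-10-oxo-8-[(triisopropylsilyl)oxy]dodeca-2,6-dienoyl chloride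
Conditions: (COCl)2, N,N-dimethylformamide (cat.), CH2Cl2, 0 °C → rt; evaporate, use at once
Reagents that add atoms: oxalyl chloride O=C(Cl)C(=O)Cl
Why: Acid chloride formation through the chloroiminium salt under conditions that leave silyl ether, ketone and benzoate intact.

Step 8
Reactants: 12 (2E,6E)-dienoyl chloride
Product: 15 2,7-dimethyl-7-[(1R)-4-(benzoyloxy)-4-methyl-3-oxo-1-(triisopropylsilyloxy)pentyl]bicyclo[3.1.1]hept-2-en-6-one (C10 ketone; C7=C8 alkene; C4 methyl syn to the C6–C7–C8 bridge; C4 C5 C9 configured as in 24), via vinylketene 13 (not isolated), via exocyclic alkene isomer 14 (not isolated)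
Conditions: Et3N (5 equiv), PhMe, 110 °C, slow addition of 12 to high dilution; filter, concentrate; then RhCl3·3H2O (5 mol %), EtOH, 70 °C; chromatography
Reagents that add atoms: none
Why: Et3N removes HCl from the (2E)-enoyl chloride, mainly across C10 and the C8 methyl (the γ-carbon on the side of the acyl group), to give vinylketene 13, whose electrophilic central carbon C10 bonds to the less substituted alkene carbon C5 while positive charge builds on tertiary C4 and the nucleophilic ketene carbon C9 closes onto C4 on the same face, an asynchronous thermal [2+2] cycloaddition. The closest known reaction type is the intramolecular vinylketene–alkene cycloaddition of geranoyl- and farnesoyl-type chlorides to chrysanthenone-type bicyclo[3.1.1]heptan-6-ones. The cyclobutanone C4–C5–C10–C9 and the six-membered ring C4–C5–C6–C7–C8–C9 close together in the crossed (bridged) mode, since the fused bicyclo[3.2.0] alternative would require C10 to bond to the more substituted C4. C5 and C9 are fixed relative to C4 by the bridged ring system and C4 by suprafacial addition to the (6E)-alkene (methyl cis to C6, C3 chain on the opposite face), while the absolute sense of all three depends on the alkene face, which the (3R)-silyloxy centre must select: with C3–H turned towards the C4 methyl (least A(1,2) strain) and the large OSi(iPr)3 group anti to the incoming ketene the required face is attacked, whereas the competing inside-alkoxy arrangement gives the C4,C5,C9-epimeric series, a diastereomer to be removed by chromatography. RhCl3 then moves the exocyclic double bond of 14 into the ring (metal hydride addition–elimination, a known isomerisation of methylenecycloalkanes), converging 14 and any directly formed endocyclic isomer on 15. The step needs crossed regiochemistry, secured by cation stabilisation at C4, and facial selectivity, secured only by the C3 centre and therefore the least certain point of the route.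

Step 9
Reactants: 15 bicyclic diketone benzoate
Product: 16 7-hydroxy-2,6,6,9-tetramethyl-3-[(triisopropylsilyl)oxy]tricyclo[5.4.0.0^2,8]undec-9-en-5-one (C1 ketone; C10 hydroxyl syn to the C6–C7–C8 bridge; C10–C11 bond closed)
Conditions: SmI2 (2.5 equiv), THF, −78 → −20 °C; aq. NH4Cl
Reagents that add atoms: none
Why: Electron transfer from divalent samarium to the C1 ketone expels the α-benzoate and gives the C11 samarium enolate regiospecifically, which adds to the strained C10 carbonyl in a Reformatsky-type intramolecular aldol reaction; the chain on C4 can reach C10 only from the face remote from the C6–C7–C8 bridge, which fixes C10.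

Step 10
Reactants: 16 tricyclic ketol
Product: 17 methyl 2,6,6,9-tetramethyl-5-oxo-3-[(triisopropylsilyl)oxy]tricyclo[5.4.0.0^2,8]undec-9-en-7-yl oxalate
Conditions: MeO2CCOCl, pyridine, 4-(dimethylamino)pyridine (cat.), CH2Cl2, 0 °C → rt
Reagents that add atoms: methyl chlorooxoacetate COC(=O)C(=O)Cl
Why: Acylation of the tertiary cyclobutanol with a small, highly electrophilic acid chloride gives the tertiary methyl oxalate needed for radical C–O cleavage, the weakly basic medium avoiding retro-aldol opening of the β-hydroxy ketone.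

Step 11
Reactants: 17 tertiary methyl oxalate
Product: 18 2,6,6,9-tetramethyl-3-[(triisopropylsilyl)oxy]tricyclo[5.4.0.0^2,8]undec-9-en-5-one (C10–H syn to the C6–C7–C8 bridge as in 24)
Conditions: Bu3SnH (5 equiv, at least 0.5 M), 2,2'-azobis(2-methylpropionitrile) (cat.), PhMe, 110 °C
Reagents that add atoms: none
Why: Barton–McCombie-type radical deoxygenation of a tertiary methyl oxalate, in which the C10 radical can accept hydrogen only on the face syn to the C6–C7–C8 bridge because C11 is tied to C4 through the seven-membered ring, the high tin hydride concentration being meant to outrun 1,2-acyl migration of this β-keto radical.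

Step 12
Reactants: 18 tricyclic silyloxy ketone
Product: 19 3-hydroxy-2,6,6,9-tetramethyltricyclo[5.4.0.0^2,8]undec-9-en-5-one ((3R)-β-hydroxy ketone)
Conditions: HF·pyridine, pyridine, THF, 0 °C → rt
Reagents that add atoms: none
Why: Fluoride-mediated cleavage of the silyl ether in a buffered, weakly acidic medium that avoids β-elimination or retro-aldol reaction of the β-hydroxy ketone and acid-catalysed rearrangement of the pinene-type alkene.

Step 13
Reactants: 19 β-hydroxy ketone; 20 isobutyraldehyde
Product: 21 5-hydroxy-2,6,6,9-tetramethyltricyclo[5.4.0.0^2,8]undec-9-en-3-yl 2-methylpropanoate (O3 isobutyrate; free C1 hydroxyl trans to O3)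
Conditions: SmI2 (0.3 equiv, premixed with the aldehyde), THF, −10 °C
Reagents that add atoms: none
Why: Evans–Tishchenko reduction, in which the samarium-bound hemiacetal formed at O3 delivers hydride to C1 through a six-membered transition state on the face that O3 occupies, so that O1 ends trans to O3 on the seven-membered ring (1,3-anti, C1 R) and O3 leaves as the isobutyrate.

Step 14
Reactants: 21 hydroxy isobutyrate; 22 methacrylic anhydride
Product: 23 2,6,6,9-tetramethyl-3-(2-methylpropanoyloxy)tricyclo[5.4.0.0^2,8]undec-9-en-5-yl 2-methylprop-2-enoate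
Conditions: 4-(dimethylamino)pyridine, Et3N, 2,6-di-tert-butyl-4-methylphenol (trace), CH2Cl2, rt
Reagents that add atoms: none
Why: Nucleophile-catalysed esterification of the remaining secondary alcohol through the N-acylpyridinium ion, the phenol suppressing radical polymerisation of the methacrylate.

Step 15
Reactants: 23 diester
Product: 24 CNP0214356.1, 2,6,6,9-tetramethyl-3-(2-methylpropanoyloxy)-11-oxotricyclo[5.4.0.0^2,8]undec-9-en-5-yl 2-methylprop-2-enoate ((1R,3R,4R,5R,9R,10S) in the atom labels used here)
Conditions: CrO3, 3,5-dimethylpyrazole, CH2Cl2, −20 °C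
Reagents that add atoms: chromium trioxide O=[Cr](=O)=O
Why: Allylic oxidation of the ring methylene C6 by the hexavalent chromium–pyrazole complex, the regiochemistry by which α-pinene-type alkenes give verbenone-type enones; the bridgehead C9–H and the C8 methyl should react more slowly and the esters and the electron-poor methacrylate are inert.

Compound list
1 | 3-hydroxy-3-methylbutan-2-one | CC(=O)C(C)(C)O | starting material
2 | 2-methyl-3-oxobutan-2-yl benzoate | CC(=O)C(C)(C)OC(=O)c1ccccc1 | intermediate
3 | geranyl acetate | CC(C)=CCC/C(C)=C/COC(C)=O | starting material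
4 | (2E,6E)-8-hydroxy-3,7-dimethylocta-2,6-dien-1-yl acetate | CC(=O)OC/C=C(C)/CC/C=C(C)/CO | intermediate
5 | (2E,6E)-3,7-dimethyl-8-oxoocta-2,6-dien-1-yl acetate | CC(=O)OC/C=C(C)/CC/C=C(C)/C=O | intermediate
6 | enol diisopinocampheylborinate of 2 | C=C(OB([C@@H]1C[C@@H]2C[C@H]([C@H]1C)C2(C)C)[C@@H]1C[C@@H]2C[C@H]([C@H]1C)C2(C)C)C(C)(C)OC(=O)c1ccccc1 | intermediate
7 | (2E,6E,8R)-1-acetoxy-8-hydroxy-3,7,11-trimethyl-10-oxododeca-2,6-dien-11-yl benzoate | CC(=O)OC/C=C(C)/CC/C=C(C)/[C@H](O)CC(=O)C(C)(C)OC(=O)c1ccccc1 | intermediate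
8 | 8-O-triisopropylsilyl ether of 7 | CC(=O)OC/C=C(C)/CC/C=C(C)/[C@H](O[Si](C(C)C)(C(C)C)C(C)C)CC(=O)C(C)(C)OC(=O)c1ccccc1 | intermediate
9 | (2E,6E,8R)-1-hydroxy-3,7,11-trimethyl-10-oxo-8-[(triisopropylsilyl)oxy]dodeca-2,6-dien-11-yl benzoate | OC/C=C(C)/CC/C=C(C)/[C@H](O[Si](C(C)C)(C(C)C)C(C)C)CC(=O)C(C)(C)OC(=O)c1ccccc1 | intermediate
10 | (2E,6E,8R)-enal corresponding to 9 | O=C/C=C(C)/CC/C=C(C)/[C@H](O[Si](C(C)C)(C(C)C)C(C)C)CC(=O)C(C)(C)OC(=O)c1ccccc1 | intermediate
11 | (2E,6E,8R)-11-(benzoyloxy)-3,7,11-trimethyl-10-oxo-8-[(triisopropylsilyl)oxy]dodeca-2,6-dienoic acid | OC(=O)/C=C(C)/CC/C=C(C)/[C@H](O[Si](C(C)C)(C(C)C)C(C)C)CC(=O)C(C)(C)OC(=O)c1ccccc1 | intermediate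
12 | acid chloride of 11, precursor of the key step | O=C(Cl)/C=C(C)/CC/C=C(C)/[C@H](O[Si](C(C)C)(C(C)C)C(C)C)CC(=O)C(C)(C)OC(=O)c1ccccc1 | intermediate
13 | cross-conjugated vinylketene (HCl lost across C10 and the C8 methyl) | O=C=CC(=C)CC/C=C(C)/[C@H](O[Si](C(C)C)(C(C)C)C(C)C)CC(=O)C(C)(C)OC(=O)c1ccccc1 | intermediate
14 | exocyclic isomer of 15: 7-methyl-2-methylidenebicyclo[3.1.1]heptan-6-one with the same C7 side chain | CC(C)(OC(=O)c1ccccc1)C(=O)C[C@@H](O[Si](C(C)C)(C(C)C)C(C)C)[C@@]2(C)[C@@H]3CCC(=C)[C@H]2C3=O | intermediate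
15 | 2,7-dimethyl-7-[(1R)-4-(benzoyloxy)-4-methyl-3-oxo-1-(triisopropylsilyloxy)pentyl]bicyclo[3.1.1]hept-2-en-6-one, product of the key step | CC(C)(OC(=O)c1ccccc1)C(=O)C[C@@H](O[Si](C(C)C)(C(C)C)C(C)C)[C@@]2(C)[C@@H]3CC=C(C)[C@H]2C3=O | intermediate
16 | 7-hydroxy-2,6,6,9-tetramethyl-3-[(triisopropylsilyl)oxy]tricyclo[5.4.0.0^2,8]undec-9-en-5-one | O=C1C[C@@H](O[Si](C(C)C)(C(C)C)C(C)C)[C@@]2(C)[C@@H]3CC=C(C)[C@H]2[C@]3(O)C1(C)C | intermediate
17 | methyl oxalate of 16 at the C10 hydroxyl | O=C1C[C@@H](O[Si](C(C)C)(C(C)C)C(C)C)[C@@]2(C)[C@@H]3CC=C(C)[C@H]2[C@]3(OC(=O)C(=O)OC)C1(C)C | intermediate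
18 | 2,6,6,9-tetramethyl-3-[(triisopropylsilyl)oxy]tricyclo[5.4.0.0^2,8]undec-9-en-5-one | O=C1C[C@@H](O[Si](C(C)C)(C(C)C)C(C)C)[C@@]2(C)[C@@H]3CC=C(C)[C@H]2[C@@H]3C1(C)C | intermediate
19 | 3-hydroxy-2,6,6,9-tetramethyltricyclo[5.4.0.0^2,8]undec-9-en-5-one | O=C1C[C@@H](O)[C@@]2(C)[C@@H]3CC=C(C)[C@H]2[C@@H]3C1(C)C | intermediate
20 | isobutyraldehyde | CC(C)C=O | starting material
21 | 5-hydroxy-2,6,6,9-tetramethyltricyclo[5.4.0.0^2,8]undec-9-en-3-yl 2-methylpropanoate | O[C@@H]1C[C@@H](OC(=O)C(C)C)[C@@]2(C)[C@@H]3CC=C(C)[C@H]2[C@@H]3C1(C)C | intermediate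
22 | methacrylic anhydride | C=C(C)C(=O)OC(=O)C(C)=C | starting material
23 | 2,6,6,9-tetramethyl-3-(2-methylpropanoyloxy)tricyclo[5.4.0.0^2,8]undec-9-en-5-yl 2-methylprop-2-enoate | C=C(C)C(=O)O[C@@H]1C[C@@H](OC(=O)C(C)C)[C@@]2(C)[C@@H]3CC=C(C)[C@H]2[C@@H]3C1(C)C | intermediate
24 | CNP0214356.1 | C=C(C)C(=O)O[C@@H]1C[C@@H](OC(=O)C(C)C)[C@@]2(C)[C@@H]3C(=O)C=C(C)[C@H]2[C@@H]3C1(C)C | target

Total step count: 15. Longest linear sequence: 14 steps (steps 2 to 15, from geranyl acetate).

Steps most likely to fail

Step 8. The ketene may discriminate poorly between the two faces of the C4=C5 alkene, or prefer the inside-alkoxy arrangement, so that much of the material enters the C4,C5,C9-epimeric series. The resulting mixture of two facial series, each as exo- and endocyclic alkene, may in addition be depleted at the RhCl3 stage by ring opening or acyl shift of the strained β,γ-unsaturated cyclobutanone. The unwanted facial series is a separable diastereomer and cannot be repaired downstream, so a poor facial preference only lowers throughput. Fallback: convergence and separation are moved behind the ring closure. Setting out from 12, the reaction is stopped after the Et3N stage and the exocyclic cycloadduct 14 is isolated as the mixture of facial series. SmI2 in THF closes the C10–C11 bond to the exocyclic tricyclic ketol F1, a rigid compound at which the two facial series should separate cleanly. Oxalylation (MeO2CCOCl, pyridine) gives the oxalate F2, and Bu3SnH reduction gives the exocyclic tricyclic ketone F3, which no longer contains the cyclobutanone. RhCl3·3H2O in EtOH then moves the double bond into the ring and the route is rejoined at 18.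

Step 11. The C10 radical lies β to the C1 carbonyl and may undergo 1,2-acyl migration (contraction of the seven-membered ring) faster than hydrogen transfer; the congested β-hydroxy ketone may also open by retro-aldol cleavage on the way to the oxalate. Fallback: the C1 carbonyl is removed before the radical is made, by changing the order of events. Setting out from 16, HF·pyridine gives the dihydroxy ketone F4. Evans–Tishchenko reduction with 20 and catalytic SmI2 gives the C3 isobutyrate F5 with free C1 and C10 hydroxyls. Et3SiCl and imidazole silylate only the secondary C1 hydroxyl to give the triethylsilyl ether F6. The tertiary alcohol is converted with MeO2CCOCl and pyridine into the oxalate F7 and reduced with Bu3SnH and 2,2'-azobis(2-methylpropionitrile) to the C10-deoxygenated silyl ether F8, whose radical has no β-carbonyl. HF·pyridine removes the triethylsilyl group and the route is rejoined at 21.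

Step 3. The isopinocampheyl ligands may induce only moderately with this hindered methyl ketone, so that 7 and every later compound fall short of enantiomeric purity. Fallback: asymmetric induction is replaced by resolution. Setting out from 2 and 5, the achiral boron enolate of 2 [(c-C6H11)2BCl, Et3N, Et2O; H2O2 work-up] gives the racemic aldol F9; a lithium enolate is avoided because it could attack the neighbouring benzoate. Kinetic resolution by tartrate-directed epoxidation [Ti(OiPr)4, L-(+)-diisopropyl tartrate, t-BuOOH (0.6 equiv), 4 Å molecular sieves, CH2Cl2, −20 °C] should convert the (S)-alcohol into the erythro epoxy alcohol F10 and leave the (R)-alcohol, so that the route is rejoined at 7. The same resolution can be applied to enantio-enriched 7 from step 3.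

Further compounds
F1 | step 8 | 7-hydroxy-2,6,6-trimethyl-9-methylidene-3-[(triisopropylsilyl)oxy]tricyclo[5.4.0.0^2,8]undecan-5-one | O=C1C[C@@H](O[Si](C(C)C)(C(C)C)C(C)C)[C@@]2(C)[C@@H]3CCC(=C)[C@H]2[C@]3(O)C1(C)C
F2 | step 8 | methyl oxalate of F1 at the C10 hydroxyl | O=C1C[C@@H](O[Si](C(C)C)(C(C)C)C(C)C)[C@@]2(C)[C@@H]3CCC(=C)[C@H]2[C@]3(OC(=O)C(=O)OC)C1(C)C
F3 | step 8 | 2,6,6-trimethyl-9-methylidene-3-[(triisopropylsilyl)oxy]tricyclo[5.4.0.0^2,8]undecan-5-one | O=C1C[C@@H](O[Si](C(C)C)(C(C)C)C(C)C)[C@@]2(C)[C@@H]3CCC(=C)[C@H]2[C@@H]3C1(C)C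
F4 | step 11 | 3,7-dihydroxy-2,6,6,9-tetramethyltricyclo[5.4.0.0^2,8]undec-9-en-5-one | O=C1C[C@@H](O)[C@@]2(C)[C@@H]3CC=C(C)[C@H]2[C@]3(O)C1(C)C
F5 | step 11 | 5,7-dihydroxy-2,6,6,9-tetramethyltricyclo[5.4.0.0^2,8]undec-9-en-3-yl 2-methylpropanoate | O[C@@H]1C[C@@H](OC(=O)C(C)C)[C@@]2(C)[C@@H]3CC=C(C)[C@H]2[C@]3(O)C1(C)C
F6 | step 11 | 7-hydroxy-2,6,6,9-tetramethyl-5-[(triethylsilyl)oxy]tricyclo[5.4.0.0^2,8]undec-9-en-3-yl 2-methylpropanoate | CC[Si](CC)(CC)O[C@@H]1C[C@@H](OC(=O)C(C)C)[C@@]2(C)[C@@H]3CC=C(C)[C@H]2[C@]3(O)C1(C)C
F7 | step 11 | methyl oxalate of F6 at the C10 hydroxyl | CC[Si](CC)(CC)O[C@@H]1C[C@@H](OC(=O)C(C)C)[C@@]2(C)[C@@H]3CC=C(C)[C@H]2[C@]3(OC(=O)C(=O)OC)C1(C)C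
F8 | step 11 | 2,6,6,9-tetramethyl-5-[(triethylsilyl)oxy]tricyclo[5.4.0.0^2,8]undec-9-en-3-yl 2-methylpropanoate | CC[Si](CC)(CC)O[C@@H]1C[C@@H](OC(=O)C(C)C)[C@@]2(C)[C@@H]3CC=C(C)[C@H]2[C@@H]3C1(C)C
F9 | step 3 | racemic (2E,6E)-1-acetoxy-8-hydroxy-3,7,11-trimethyl-10-oxododeca-2,6-dien-11-yl benzoate | CC(=O)OC/C=C(C)/CC/C=C(C)/C(O)CC(=O)C(C)(C)OC(=O)c1ccccc1
F10 | step 3 | erythro 6,7-epoxide of the (8S)-enantiomer of 7 | CC(=O)OC/C=C(C)/CC[C@@H]1O[C@@]1(C)[C@@H](O)CC(=O)C(C)(C)OC(=O)c1ccccc1
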